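## Retrosynthetic overview

1. Feature: each side ring carries, in order, C1′ (CH2 bridge), C2′ (OH), C3′ (CH3), C4′ (OCH3), C5′ (butanoyl) and C6′ (OH). The methoxy carbon C4′ lies ortho to the butanoyl C=O, and once its oxygen is deleted, C4′–H is the single aryl C–H left on any of the three benzene rings.
2. Agrimol C ⇐ (methanolysis of seven acetates, then O-methylation) heptaacetate bis-phenol ⇐ (two C4′–O bonds by ketone-directed, palladium-catalysed C–H oxygenation) heptaacetate of the trimer lacking both C4′ oxygens.
3. Deoxy trimer ⇐ two aryl–CH2 bonds: the dimethylaminomethyl (Mannich) derivative of 2,4-dihydroxy-5-methylbutyrophenone (2 equiv) plus butyrylphloroglucinol. The ketone ⇐ 4-methylresorcinol + butanoic acid.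
4. No ring is formed; the three benzene rings are bought. Order of events: side ring acylated, aminomethylated, two side rings joined to the central ring, all phenols acetylated, both side rings oxygenated, methylated, unmasked.

Key step: step 5

Remark (assumption): the trimer is assembled from the side-ring Mannich base and not by a one-pot formaldehyde condensation. The side ring has one nucleophilic carbon and, as its Mannich base, can act only as an electrophile, so homo-coupled products are excluded. Butyrylphloroglucinol is taken to be purchasable.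

## Route

Step 1
Reactants: 1 4-methylresorcinol; 2 butanoic acid
Product: 3 1-(2,4-dihydroxy-5-methylphenyl)butan-1-one
Conditions: ZnCl2 (anhydrous, 1.5 equiv), butanoic acid (excess), 135 °C; then dilute aq. HCl
Reagents that add atoms: none
Why: Nencki reaction (ZnCl2-mediated Friedel–Crafts acylation with the free acid) should attack C6 of 4-methylresorcinol, which is para to one hydroxyl, ortho to the other and less crowded than C2 between the two hydroxyls, while C5 is meta to both and unreactive.

Step 2
Reactants: 3 1-(2,4-dihydroxy-5-methylphenyl)butan-1-one; 4 formaldehyde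
Product: 5 1-[3-[(dimethylamino)methyl]-2,4-dihydroxy-5-methylphenyl]butan-1-one
Conditions: 37% aq. CH2O, 40% aq. Me2NH, EtOH, 0 °C → rt
Reagents that add atoms: dimethylamine, CNC
Why: Phenolic Mannich reaction, in which the iminium ion can only attack C3 between the two hydroxyls, because the other free ring carbon is meta to both hydroxyls and ortho to the ketone.

Step 3
Reactants: 5 1-[3-[(dimethylamino)methyl]-2,4-dihydroxy-5-methylphenyl]butan-1-one (2.2 equiv); 6 1-(2,4,6-trihydroxyphenyl)butan-1-one (butyrylphloroglucinol)
Product: 8 1-[3,5-bis[(3-butanoyl-2,6-dihydroxy-5-methylphenyl)methyl]-2,4,6-trihydroxyphenyl]butan-1-one (heptaphenol trimer), via ortho-quinone methide 7 (not isolated)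
Conditions: 1,4-dioxane, 100 °C, slow N2 purge
Reagents that add atoms: none
Why: Thermal loss of dimethylamine from the ortho-hydroxybenzylamine gives ortho-quinone methide 7, which is trapped by conjugate C-alkylation (Friedel–Crafts-type) at C3 and then C5 of the phloroglucinol, and since 5 has no nucleophilic ring carbon only cross-coupling can occur.

Step 4
Reactants: 8 heptaphenol trimer
Product: 9 1-[2,4,6-triacetoxy-3,5-bis[(2,6-diacetoxy-3-butanoyl-5-methylphenyl)methyl]phenyl]butan-1-one (heptaacetate)
Conditions: Ac2O (excess), pyridine, DMAP (cat.), rt → 40 °C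
Reagents that add atoms: acetic anhydride, CC(=O)OC(C)=O
Why: DMAP-catalysed O-acylation should esterify all seven phenols, including the hydrogen-bonded and doubly ortho-substituted ones, which frees the ketone carbonyls from chelation and makes the rings and bridges electron-poor for the next step.

Step 5
Reactants: 9 heptaacetate of the deoxy trimer
Product: 11 1-[2,4,6-triacetoxy-3,5-bis[(2,6-diacetoxy-3-butanoyl-4-hydroxy-5-methylphenyl)methyl]phenyl]butan-1-one (heptaacetate bis-phenol), via bis(trifluoroacetate) 10 (not isolated)
Conditions: Pd(OAc)2 (20 mol %), K2S2O8 (5 equiv), CF3CO2H, 50 °C; then pH 7 phosphate buffer, rt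
Reagents that add atoms: trifluoroacetic acid, OC(=O)C(F)(F)F
Why: Proposed new method: each side-ring butanoyl oxygen, no longer held in a hydrogen bond, should bind electrophilic divalent palladium (Pd(O2CCF3)2 formed in situ) and deliver it to C4′–H by concerted metalation–deprotonation, giving a five-membered palladacycle that K2S2O8 oxidises to tetravalent palladium, from which C–O reductive elimination releases the aryl trifluoroacetate 10 and regenerates divalent palladium; buffered water then cleaves only the two very labile trifluoroacetates. The closest known reaction type is the ketone-directed ortho-hydroxylation of simple aryl ketones with Pd(OAc)2 or [RuCl2(p-cymene)]2 and persulfate in CF3CO2H, which has not been shown twice in one molecule on a pentasubstituted ring at a C–H flanked by a methyl group. No ring of the product is closed (the palladacycle is transient) and no stereocentre is formed. Site selectivity is needed and is built into 9, because C4′–H is the only aromatic hydrogen, the other ortho position of each side-ring ketone carries an acetate and the central ketone has no ortho hydrogen. Chemoselectivity against oxidation of the two diarylmethane CH2 groups is also needed and should come from the seven acetates, which make all three rings electron-poor, and from the four ortho substituents that crowd each bridge. Over-oxidation should be limited because the new oxygen stays masked as the electron-withdrawing trifluoroacetate until work-up.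

Step 6
Reactants: 11 heptaacetate bis-phenol
Product: 12 1-[2,4,6-triacetoxy-3,5-bis[(2,6-diacetoxy-3-butanoyl-4-methoxy-5-methylphenyl)methyl]phenyl]butan-1-one (heptaacetate bis-methyl ether)
Conditions: PPh3, DIAD, MeOH, THF, 0 °C → rt
Reagents that add atoms: methanol, CO
Why: Mitsunobu etherification methylates the two C4′ hydroxyls, the only acidic O–H groups present, and by activating methanol instead of generating a free phenoxide it should avoid acetyl transfer between oxygens.

Step 7
Reactants: 12 heptaacetate bis-methyl ether
Product: 13 Agrimol C, 1-[3,5-bis[(3-butanoyl-2,6-dihydroxy-4-methoxy-5-methylphenyl)methyl]-2,4,6-trihydroxyphenyl]butan-1-one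
Conditions: K2CO3 (10 equiv), degassed MeOH–THF, 0 °C → rt, Ar; then 1 M HCl
Reagents that add atoms: none
Why: Base-mediated transesterification (methanolysis) removes the seven aryl acetates, which are far more labile than the aryl methyl ethers and ketones, while low temperature, short contact and exclusion of air guard against base-induced migration of the methylene bridges and oxidation of the phloroglucinol rings.

## Compound list

1 | 4-methylresorcinol | Cc1ccc(O)cc1O | starting material
2 | butanoic acid | CCCC(=O)O | starting material
3 | 1-(2,4-dihydroxy-5-methylphenyl)butan-1-one | CCCC(=O)c1cc(C)c(O)cc1O | intermediate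
4 | formaldehyde | C=O | starting material
5 | 1-[3-[(dimethylamino)methyl]-2,4-dihydroxy-5-methylphenyl]butan-1-one | CCCC(=O)c1cc(C)c(O)c(CN(C)C)c1O | intermediate
6 | 1-(2,4,6-trihydroxyphenyl)butan-1-one (butyrylphloroglucinol) | CCCC(=O)c1c(O)cc(O)cc1O | starting material
7 | 4-butanoyl-3-hydroxy-6-methyl-2-methylidenecyclohexa-3,5-dien-1-one (ortho-quinone methide, not isolated) | CCCC(=O)C1=C(O)C(=C)C(=O)C(C)=C1 | intermediate
8 | 1-[3,5-bis[(3-butanoyl-2,6-dihydroxy-5-methylphenyl)methyl]-2,4,6-trihydroxyphenyl]butan-1-one | CCCC(=O)c1c(O)c(Cc2c(O)c(C)cc(C(=O)CCC)c2O)c(O)c(Cc2c(O)c(C)cc(C(=O)CCC)c2O)c1O | intermediate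
9 | 1-[2,4,6-triacetoxy-3,5-bis[(2,6-diacetoxy-3-butanoyl-5-methylphenyl)methyl]phenyl]butan-1-one | CCCC(=O)c1c(OC(C)=O)c(Cc2c(OC(C)=O)c(C)cc(C(=O)CCC)c2OC(C)=O)c(OC(C)=O)c(Cc2c(OC(C)=O)c(C)cc(C(=O)CCC)c2OC(C)=O)c1OC(C)=O | intermediate
10 | 1-[2,4,6-triacetoxy-3,5-bis[[2,6-diacetoxy-3-butanoyl-5-methyl-4-(trifluoroacetoxy)phenyl]methyl]phenyl]butan-1-one (not isolated) | CCCC(=O)c1c(OC(C)=O)c(Cc2c(OC(C)=O)c(C)c(OC(=O)C(F)(F)F)c(C(=O)CCC)c2OC(C)=O)c(OC(C)=O)c(Cc2c(OC(C)=O)c(C)c(OC(=O)C(F)(F)F)c(C(=O)CCC)c2OC(C)=O)c1OC(C)=O | intermediate
11 | 1-[2,4,6-triacetoxy-3,5-bis[(2,6-diacetoxy-3-butanoyl-4-hydroxy-5-methylphenyl)methyl]phenyl]butan-1-one | CCCC(=O)c1c(OC(C)=O)c(Cc2c(OC(C)=O)c(C)c(O)c(C(=O)CCC)c2OC(C)=O)c(OC(C)=O)c(Cc2c(OC(C)=O)c(C)c(O)c(C(=O)CCC)c2OC(C)=O)c1OC(C)=O | intermediate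
12 | 1-[2,4,6-triacetoxy-3,5-bis[(2,6-diacetoxy-3-butanoyl-4-methoxy-5-methylphenyl)methyl]phenyl]butan-1-one | CCCC(=O)c1c(OC(C)=O)c(Cc2c(OC(C)=O)c(C)c(OC)c(C(=O)CCC)c2OC(C)=O)c(OC(C)=O)c(Cc2c(OC(C)=O)c(C)c(OC)c(C(=O)CCC)c2OC(C)=O)c1OC(C)=O | intermediate
13 | Agrimol C | CCCC(=O)c1c(O)c(Cc2c(O)c(C)c(OC)c(C(=O)CCC)c2O)c(O)c(Cc2c(O)c(C)c(OC)c(C(=O)CCC)c2O)c1O | target

## Step count and risks

Total step count: 7. Longest linear sequence: 7 steps (1 → 13).

**Step 5 (highest risk, carries the new method).** Palladation at C4′–H, buttressed by the C3′ methyl group and the ketone on a fully substituted ring, may be too slow. Sulfate radicals from persulfate may then abstract hydrogen from the diarylmethane bridges, or the reaction may stop after one of the two oxygenations. The fallback uses only known chemistry and installs the oxygen before the rings are joined. It sets out from 6 and returns to the route at 13.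
- C-methylation of 6 (MeI, NaOMe, MeOH, 0 °C) should give 1-(2,4,6-trihydroxy-3-methylphenyl)butan-1-one F1.
- MOMCl (2.1 equiv) and iPr2NEt in CH2Cl2 should protect the para hydroxyl and the less hindered ortho hydroxyl, leaving the hydrogen-bonded hydroxyl between methyl and butanoyl free, to give 1-[2-hydroxy-4,6-bis(methoxymethoxy)-3-methylphenyl]butan-1-one F2.
- Methylation of that hydroxyl (MeI, K2CO3, acetone, reflux) should give 1-[2-methoxy-4,6-bis(methoxymethoxy)-3-methylphenyl]butan-1-one F3.
- HCl in MeOH at 40 °C should remove both acetals to give 1-(4,6-dihydroxy-2-methoxy-3-methylphenyl)butan-1-one F4.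
- A Mannich reaction at its only free ring carbon (aq. CH2O, aq. Me2NH, EtOH) should give 1-[3-[(dimethylamino)methyl]-2,4-dihydroxy-6-methoxy-5-methylphenyl]butan-1-one F5.
- Heating F5 (2.2 equiv) with 6 in dioxane at 100 °C, as in step 3, should expel dimethylamine and give 13 directly.

**Step 3.** The quinone methide may oligomerise with itself, the reaction may stall after the first bridge, or liberated amine may cause exchange of the bridges at 100 °C. The fallback reverses the polarity of the coupling; it sets out from 6 and returns at 8. A twofold Mannich reaction of 6 (excess aq. CH2O and aq. Me2NH, EtOH) should give 1-[3,5-bis[(dimethylamino)methyl]-2,4,6-trihydroxyphenyl]butan-1-one F6. Heating F6 in dioxane with an excess of 3 as the nucleophile, which reacts at its carbon between the two hydroxyls, should give 8.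

**Step 6.** The hydrogen-bonded phenol flanked by methyl and butanoyl may be too poor a nucleophile toward the methoxyphosphonium ion, so that the reduced azodicarboxylate is alkylated instead and methylation remains incomplete. The fallback changes the mode of activation from alcohol activation to a hard methyl electrophile. It sets out from 11 and returns at 12, using Me3OBF4 with 1,8-bis(dimethylamino)naphthalene in CH2Cl2 at 0 °C, a non-nucleophilic medium in which the acetates should stay in place. This fallback makes no new compound (F0).

## Further compounds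

F1 | step 5 | 1-(2,4,6-trihydroxy-3-methylphenyl)butan-1-one | CCCC(=O)c1c(O)cc(O)c(C)c1O
F2 | step 5 | 1-[2-hydroxy-4,6-bis(methoxymethoxy)-3-methylphenyl]butan-1-one | CCCC(=O)c1c(O)c(C)c(OCOC)cc1OCOC
F3 | step 5 | 1-[2-methoxy-4,6-bis(methoxymethoxy)-3-methylphenyl]butan-1-one | CCCC(=O)c1c(OC)c(C)c(OCOC)cc1OCOC
F4 | step 5 | 1-(4,6-dihydroxy-2-methoxy-3-methylphenyl)butan-1-one | CCCC(=O)c1c(OC)c(C)c(O)cc1O
F5 | step 5 | 1-[3-[(dimethylamino)methyl]-2,4-dihydroxy-6-methoxy-5-methylphenyl]butan-1-one | CCCC(=O)c1c(OC)c(C)c(O)c(CN(C)C)c1O
F6 | step 3 | 1-[3,5-bis[(dimethylamino)methyl]-2,4,6-trihydroxyphenyl]butan-1-one | CCCC(=O)c1c(O)c(CN(C)C)c(O)c(CN(C)C)c1O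
F0 | step 6 | none | none
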